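**Route proposal for selaginellin F: a tethered tetrayne is cycloaromatised to an aryne and trapped by resorcinol**

## Analysis of the target

Selaginellin F is built on a central benzene, ring A, in which four neighbouring positions carry four different carbon substituents. C1 holds the diarylmethylene carbon, C2 the 2,4-dihydroxyphenyl ring B, C5 a hydroxymethyl group and C6 a (4-hydroxyphenyl)ethynyl group; C3 and C4 carry hydrogen. The carbon on C1 is the exocyclic carbon of a para-quinone methide. Its two aryl partners (the 4-hydroxyphenyl ring C and the cyclohexadienone ring D) interconvert by tautomerism, so at the carbinol oxidation level they are the same 4-oxygenated aryl group. The molecule has no stereocentre and no stereogenic double bond, and the biaryl axis is not hindered enough to be an element of chirality. The sensitive groups are the electrophilic quinone methide, four free phenols, a benzylic alcohol next to an alkyne (prone to cycloisomerisation) and an electron-rich diaryl alkyne. The difficulty is the contiguous C5–C6–C1–C2 substitution of ring A and the crowding at C1, which sits between an aryl and an alkynyl group. The strategy rests on one pattern in ring A: an alkynyl group at C6, an oxygenated one-carbon unit at C5, a hydrogen at C3 and an ortho-hydroxyaryl group at C2. This is what remains when an ester-tethered tetrayne closes to a lactone-fused aryne (C2≡C3) and a phenol adds across it.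

## Retrosynthetic reasoning

Target 29 to carbinol 27. The quinone methide is the dehydration product of a triaryl carbinol with a para-hydroxyphenyl group. It is unmasked last, by acid cleavage of five methoxymethyl ethers and ionisation of the tertiary hydroxyl through cation 28. All earlier steps then run on a protected, non-electrophilic compound.

Carbinol 27 to ketone 25 and aryllithium 26. The bond from the carbinol carbon to one of its two equivalent aryl groups is cut. The other aryl group and the carbonyl carbon are already on C1, so a small, unhindered aryllithium (from iodide 24) is delivered to a ketone. A hindered ring A nucleophile is never needed.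

Ketone 25 to terminal alkyne 22 and iodide 24. The sp–sp2 bond between the alkyne and its aryl group is cut (Sonogashira). The alkyne terminus has to carry a bulky silyl cap through the ring-forming step, so the aryl group is introduced only afterwards. Iodide 24 comes from 4-iodophenol 23.

Alkyne 22 to silyl compound 21 to acid 20. The hydrogen at C4 is traced back to a carboxyl group, which is removed by silver-catalysed protodecarboxylation. This carboxyl is the remnant of the tether. One fluoride treatment removes both silyl groups of 21.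

Acid 20 to phthalide 17 (and free bisphenol 16). The C4 carboxyl and the C5 oxymethyl group are rejoined as a five-membered lactone. In the forward direction the lactone is opened and the liberated hydroxymethyl group is silylated at once, because the free hydroxy acid would reclose.

Phthalide 16 to tetrayne 13 and resorcinol 14 (key disconnection). A retro-ene cut of the C2–ring B bond and the C3–H bond gives aryne 15 and resorcinol 14. Cutting C1–C6 and C4–C5 then opens ring A and the lactone to the acyclic tetrayne 13. These cuts are chosen because the connectivity of 13 alone fixes the position of every ring A substituent. The forward reaction has to control which diyne serves as the four-carbon unit and which aryne carbon receives carbon.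

Tetrayne 13 to carbinol 12, then to acid 11 and bromide 5. The ynone is generated last, by oxidation of the doubly activated carbinol, so that the most electrophilic form of the polyyne meets no nucleophile. The ester is cut on its alkyl side, so the forward step is carboxylate alkylation by propargylic bromide 5. This avoids carboxyl activation and acylation of the free secondary hydroxyl of 11.

Acid 11 to alkynol 8 and bromoalkyne 10. The central sp–sp bond of the diynoic acid is cut (Cadiot–Chodkiewicz). Alkynol 8 comes from aldehyde 7 and hence from 6; bromoalkyne 10 comes from propiolic acid 9.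

Bromide 5 to diynol 4, then to bromoalkyne 2 and propargyl alcohol 3. The same sp–sp disconnection is used; 2 is made from silylacetylene 1.

## Alternatives that were turned down

Alternative 1: The C2–ring B bond and the bond from C1 to the carbinol carbon are cut together. Ring A is then fluoroarene A2 (fluorine at C2, hydrogen at C1, the finished arylethynyl group at C6, a protected hydroxymethyl at C5), ring B is aryllithium A3 and the third piece is diaryl ketone A4. In the forward step A2 is lithiated at C1 and loses fluoride to give a C1≡C2 aryne; A3 adds at C2 and the new C1 aryllithium is quenched by A4 to give carbinol A1, one acid step from the target.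
- For: three fragments and the whole skeleton in one flask. It is clearly shorter and more convergent than the chosen route.
- Against: the regiochemistry of the aryne addition rests only on the inductive pull of the C6 alkynyl group. The base and A3 can also attack the diaryl alkyne or A4. The final event asks a 2,6-disubstituted aryllithium to add to a diaryl ketone, where proton capture will compete.
- Comparison: Alternative 1 wins on step count. The chosen route offers instead a ring A whose pattern is fixed by the connectivity of 13, a key step without strong base, and a C1 carbon that is already in place.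

Alternative 2: The C2–ring B bond is cut as an intramolecular C–H arylation. The precursor is aryl ester A6, in which the ring A 2-chlorobenzoic acid (carboxyl on C1) is esterified with a 3-oxygenated phenol. Palladium catalysis with a bulky trialkylphosphine closes benzo[c]chromen-6-one A5.
- For: the tether guarantees bond formation ortho to the ring B oxygen. Opening A5 with two equivalents of one aryllithium would install both equivalent aryl groups and free the ring B hydroxyl in one step. On the endgame this is stronger than the chosen route, which brings the two aryl groups in separately.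
- Against: chloride activation needs high temperature and carbonate base, under which the aryl ester can cleave. The alkyne at C6, ortho to the ester carbonyl, invites palladium-promoted oxycyclisation. A6 also presupposes a fully substituted ring A acid, so the hardest part of the target is left to unspecified arene chemistry.
- Comparison: the chosen route builds that substitution pattern in its key step, from compounds made by alkyne couplings only.

Alternative 3: The C5–carboxyl bond and the C6–alkyne bond are cut together. The C6 iodide A8 (aroyl on C1, ring B on C2) undergoes palladium catalysis mediated by a strained bicyclic alkene: ortho C–H alkoxycarbonylation at C5 by a mixed-anhydride donor, then ipso coupling with terminal alkyne A9, to give ester ketone A7.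
- For: two adjacent substituents arrive in one step, and the alkyne comes with its aryl group, so the desilylation and Sonogashira steps of the chosen route are saved.
- Against: direct ipso alkynylation competes before the palladacycle forms, and the iodide is crowded by the C1 aroyl group. A7 holds an ester that must be reduced and a ketone that must receive an aryllithium, and each reagent attacks both carbonyls. A8 again needs a pre-made 1,2,3-trisubstituted ring.
- Comparison: Alternative 3 is more convergent at C6. The chosen route delivers C5 at the alcohol oxidation level from the start and so avoids the chemoselectivity problem; it pays with the steps that delete the C4 carboxyl.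

Key step: step 10

Remark: carbinols 8, 11 and 12 are racemic; their stereocentre is erased by the oxidation in step 9, and the target has none. C1–C6 always denote the ring A atoms defined in the analysis.

## Route

Step 1
Reactants: 1 (triisopropylsilyl)acetylene
Product: 2 (bromoethynyl)triisopropylsilane
Conditions: NBS, AgNO3 (10 mol%), acetone, rt, dark
Reagents that add atoms: N-bromosuccinimide, O=C1CCC(=O)N1Br
Why: Silver-acetylide-mediated electrophilic bromination of a terminal alkyne; the bulky silyl group is inert to these conditions.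

Step 2
Reactants: 2 (bromoethynyl)triisopropylsilane; 3 propargyl alcohol
Product: 4 5-(triisopropylsilyl)penta-2,4-diyn-1-ol
Conditions: CuCl (5 mol%), NH2OH·HCl, n-BuNH2 (30% aq.), 0 °C to rt
Reagents that add atoms: none
Why: Cadiot–Chodkiewicz coupling of a bromoalkyne with a terminal alkyne; the hindered silyl bromoalkyne suppresses homocoupling and the free hydroxyl is tolerated.

Step 3
Reactants: 4 5-(triisopropylsilyl)penta-2,4-diyn-1-ol
Product: 5 (5-bromopenta-1,3-diyn-1-yl)triisopropylsilane
Conditions: CBr4, PPh3, CH2Cl2, 0 °C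
Reagents that add atoms: carbon tetrabromide, BrC(Br)(Br)Br
Why: Appel bromination of a primary propargylic alcohol under neutral conditions; the product is used soon after preparation.

Step 4
Reactants: 6 4-hydroxybenzaldehyde
Product: 7 4-(methoxymethoxy)benzaldehyde
Conditions: MOMCl, iPr2NEt, CH2Cl2, 0 °C to rt
Reagents that add atoms: chloromethyl methyl ether, COCCl
Why: Standard O-alkylation of a phenol; the acetal withstands every basic, organometallic and thermal step up to the final acid treatment.

Step 5
Reactants: 7 4-(methoxymethoxy)benzaldehyde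
Product: 8 racemic 1-[4-(methoxymethoxy)phenyl]prop-2-yn-1-ol
Conditions: HC≡CMgBr, THF, 0 °C; aq. NH4Cl
Reagents that add atoms: ethynylmagnesium bromide, C#C[Mg]Br
Why: Grignard addition of an acetylide to an aldehyde; the new stereocentre is formed racemic on purpose because step 9 oxidises it away.

Step 6
Reactants: 9 propiolic acid
Product: 10 3-bromopropiolic acid
Conditions: NBS, AgNO3 (10 mol%), acetone, rt
Reagents that add atoms: N-bromosuccinimide, O=C1CCC(=O)N1Br
Why: The same silver-catalysed alkyne bromination as in step 1, applied to the free acid.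

Step 7
Reactants: 8 racemic 1-[4-(methoxymethoxy)phenyl]prop-2-yn-1-ol; 10 3-bromopropiolic acid
Product: 11 racemic 6-hydroxy-6-[4-(methoxymethoxy)phenyl]hexa-2,4-diynoic acid
Conditions: CuCl (10 mol%), NH2OH·HCl, EtNH2 (70% aq.), MeOH/H2O, 0 °C; then cold aq. citric acid to pH 3
Reagents that add atoms: none
Why: Cadiot–Chodkiewicz coupling with the bromoalkyne present as its carboxylate salt, which is not a Michael acceptor for the amine; brief cold acidification leaves the aryl acetal intact.

Step 8
Reactants: 11 racemic 6-hydroxy-6-[4-(methoxymethoxy)phenyl]hexa-2,4-diynoic acid; 5 (5-bromopenta-1,3-diyn-1-yl)triisopropylsilane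
Product: 12 racemic 5-(triisopropylsilyl)penta-2,4-diyn-1-yl 6-hydroxy-6-[4-(methoxymethoxy)phenyl]hexa-2,4-diynoate
Conditions: KHCO3, DMF, 0 °C to rt
Reagents that add atoms: none
Why: SN2 O-alkylation of a carboxylate by a propargylic bromide; bicarbonate does not deprotonate the secondary alcohol, and because the acid is never activated it cannot acylate its own hydroxyl.

Step 9
Reactants: 12 racemic 5-(triisopropylsilyl)penta-2,4-diyn-1-yl 6-hydroxy-6-[4-(methoxymethoxy)phenyl]hexa-2,4-diynoate
Product: 13 5-(triisopropylsilyl)penta-2,4-diyn-1-yl 6-[4-(methoxymethoxy)phenyl]-6-oxohexa-2,4-diynoate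
Conditions: MnO2 (activated, excess), CH2Cl2, rt, dark; filtered and used cold without delay
Reagents that add atoms: none
Why: Selective heterogeneous oxidation of a benzylic and propargylic alcohol under neutral conditions, which spares the ester, acetal and silyl groups.

Step 10
Reactants: 13 5-(triisopropylsilyl)penta-2,4-diyn-1-yl 6-[4-(methoxymethoxy)phenyl]-6-oxohexa-2,4-diynoate; 14 resorcinol
Product: 16 6-(2,4-dihydroxyphenyl)-5-[4-(methoxymethoxy)benzoyl]-4-[(triisopropylsilyl)ethynyl]-2-benzofuran-1(3H)-one, via aryne 15 (not isolated)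
Conditions: 14 (5 equiv), 1,2-dichlorobenzene (0.02 M), 110 °C, N2
Reagents that add atoms: none
Why: Thermal hexadehydro-Diels–Alder cycloisomerisation followed by phenol ene trapping, both known for ester-tethered polyynes. Heating brings together the two alkyne carbons next to the C(=O)–O–CH2 tether; C4–C5 bonding closes the five-membered lactone and leaves a diradical delocalised over both flanking alkynes. Recombination between C1 and C6 closes the six-membered ring A as aryne 15, a net intramolecular (4+2) addition of the diynoate to the propargylic alkyne. The other recombination, at the silyl-bearing terminus, should be disfavoured because it would place a triisopropylsilyl group on the new ring next to an alkynyl substituent, whereas C1 carries a flat aroyl group. In 15 the fused five-membered ring narrows the internal angle at C3 and widens it at C2, so C2 is the electrophilic aryne carbon. Neutral resorcinol reacts through a concerted ene-type transition state: its C4 (ortho to one hydroxyl, para to the other) bonds to C2 while the hydroxyl hydrogen passes to C3, and tautomerisation of the dienone restores ring B as the 2,4-dihydroxyphenyl group. The absence of base keeps the phenol from reacting as a phenoxide, which would favour aryl ether formation; the excess of 14 and high dilution limit double arylation and oligomerisation of 13. No stereocentre is formed.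

Step 11
Reactants: 16 6-(2,4-dihydroxyphenyl)-5-[4-(methoxymethoxy)benzoyl]-4-[(triisopropylsilyl)ethynyl]-2-benzofuran-1(3H)-one
Product: 17 6-[2,4-bis(methoxymethoxy)phenyl]-5-[4-(methoxymethoxy)benzoyl]-4-[(triisopropylsilyl)ethynyl]-2-benzofuran-1(3H)-one
Conditions: MOMCl (3 equiv), iPr2NEt, CH2Cl2, 0 °C to rt
Reagents that add atoms: chloromethyl methyl ether, COCCl
Why: O-alkylation of both phenols; under base any cyclic hemiketal between the ortho-hydroxyl and the neighbouring ketone reopens to the phenoxide, which is the species alkylated.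

Step 12
Reactants: 17 6-[2,4-bis(methoxymethoxy)phenyl]-5-[4-(methoxymethoxy)benzoyl]-4-[(triisopropylsilyl)ethynyl]-2-benzofuran-1(3H)-one
Product: 20 5-[2,4-bis(methoxymethoxy)phenyl]-4-[4-(methoxymethoxy)benzoyl]-3-[(triisopropylsilyl)ethynyl]-2-{[(triisopropylsilyl)oxy]methyl}benzoic acid, via potassium hydroxy carboxylate 18 (not isolated), via silyl ester silyl ether 19 (not isolated)
Conditions: KOH (1.5 equiv), THF/H2O, rt, then evaporation; TIPSCl, imidazole, DMF, rt; K2CO3, MeOH/THF/H2O, rt; aq. citric acid, 0 °C, to pH 4–5
Reagents that add atoms: potassium hydroxide, [K+].[OH-]; chlorotriisopropylsilane, CC(C)[Si](Cl)(C(C)C)C(C)C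
Why: Saponification of the phthalide, silylation of the hydroxy carboxylate before any acidification, then selective hydrolysis of the labile silyl ester; this is the established way to keep a 2-(hydroxymethyl)benzoic acid from relactonising. Any material that does reclose simply returns 17.

Step 13
Reactants: 20 5-[2,4-bis(methoxymethoxy)phenyl]-4-[4-(methoxymethoxy)benzoyl]-3-[(triisopropylsilyl)ethynyl]-2-{[(triisopropylsilyl)oxy]methyl}benzoic acid
Product: 21 [2',4'-bis(methoxymethoxy)-4-{[(triisopropylsilyl)oxy]methyl}-3-[(triisopropylsilyl)ethynyl]biphenyl-2-yl][4-(methoxymethoxy)phenyl]methanone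
Conditions: Ag2CO3 (10 mol%), AcOH (5 mol%), DMSO, 120 °C
Reagents that add atoms: none
Why: Silver-catalysed protodecarboxylation of an ortho-substituted benzoic acid through an aryl silver intermediate that is protonated in situ; the ortho silyloxymethyl group twists the carboxylate out of plane and the para aroyl group stabilises the aryl–metal species. The hindered silyl groups are expected to tolerate monovalent silver.

Step 14
Reactants: 21 [2',4'-bis(methoxymethoxy)-4-{[(triisopropylsilyl)oxy]methyl}-3-[(triisopropylsilyl)ethynyl]biphenyl-2-yl][4-(methoxymethoxy)phenyl]methanone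
Product: 22 [3-ethynyl-4-(hydroxymethyl)-2',4'-bis(methoxymethoxy)biphenyl-2-yl][4-(methoxymethoxy)phenyl]methanone
Conditions: TBAF (3 equiv), THF, 0 °C to rt; aq. NH4Cl
Reagents that add atoms: none
Why: Fluoride cleaves the C(sp)–Si and O–Si bonds in one operation; the low temperature keeps the liberated alkoxide from adding to the neighbouring alkyne.

Step 15
Reactants: 23 4-iodophenol
Product: 24 1-iodo-4-(methoxymethoxy)benzene
Conditions: MOMCl, iPr2NEt, CH2Cl2, 0 °C to rt
Reagents that add atoms: chloromethyl methyl ether, COCCl
Why: Phenol O-alkylation; this one protected iodide serves steps 16 and 17.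

Step 16
Reactants: 22 [3-ethynyl-4-(hydroxymethyl)-2',4'-bis(methoxymethoxy)biphenyl-2-yl][4-(methoxymethoxy)phenyl]methanone; 24 1-iodo-4-(methoxymethoxy)benzene
Product: 25 [4-(hydroxymethyl)-2',4'-bis(methoxymethoxy)-3-{[4-(methoxymethoxy)phenyl]ethynyl}biphenyl-2-yl][4-(methoxymethoxy)phenyl]methanone
Conditions: Pd(PPh3)2Cl2 (3 mol%), CuI (5 mol%), Et3N/THF, rt, degassed
Reagents that add atoms: none
Why: Sonogashira coupling of a terminal alkyne with an aryl iodide at room temperature; the ketone and the free benzylic alcohol are tolerated, and the mild conditions avoid cycloisomerisation of the ortho-alkynyl benzyl alcohol.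

Step 17
Reactants: 25 [4-(hydroxymethyl)-2',4'-bis(methoxymethoxy)-3-{[4-(methoxymethoxy)phenyl]ethynyl}biphenyl-2-yl][4-(methoxymethoxy)phenyl]methanone; 24 1-iodo-4-(methoxymethoxy)benzene
Product: 27 [4-(hydroxymethyl)-2',4'-bis(methoxymethoxy)-3-{[4-(methoxymethoxy)phenyl]ethynyl}biphenyl-2-yl]bis[4-(methoxymethoxy)phenyl]methanol, via aryllithium 26 (not isolated)
Conditions: 24 (4 equiv), t-BuLi (8 equiv), THF, −78 °C; then 25, −78 to 0 °C; aq. NH4Cl
Reagents that add atoms: none
Why: Iodine–lithium exchange, then 1,2-addition of the aryllithium to the diaryl ketone; one equivalent is consumed by the hydroxyl and the excess drives addition at the hindered carbonyl. No stereocentre arises because the two aryl groups on the carbinol carbon are identical.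

Step 18
Reactants: 27 [4-(hydroxymethyl)-2',4'-bis(methoxymethoxy)-3-{[4-(methoxymethoxy)phenyl]ethynyl}biphenyl-2-yl]bis[4-(methoxymethoxy)phenyl]methanol
Product: 29 selaginellin F, 4-{[2',4'-dihydroxy-4-(hydroxymethyl)-3-[(4-hydroxyphenyl)ethynyl]biphenyl-2-yl](4-hydroxyphenyl)methylidene}cyclohexa-2,5-dien-1-one, via triarylmethylium chloride 28 (not isolated)
Conditions: HCl (3 M in MeOH)/THF, rt to 40 °C; then H2O, NaHCO3 to pH 6
Reagents that add atoms: none
Why: Acid-catalysed acetal exchange removes all five methoxymethyl groups, with methanol trapping the formaldehyde equivalent, while the tertiary carbinol ionises to the doubly para-oxygen-stabilised cation 28. Loss of a phenolic proton on neutralisation gives the quinone methide.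

## Compound list

1 | (triisopropylsilyl)acetylene | C#C[Si](C(C)C)(C(C)C)C(C)C | starting material
2 | (bromoethynyl)triisopropylsilane | BrC#C[Si](C(C)C)(C(C)C)C(C)C | intermediate
3 | propargyl alcohol | C#CCO | starting material
4 | 5-(triisopropylsilyl)penta-2,4-diyn-1-ol | OCC#CC#C[Si](C(C)C)(C(C)C)C(C)C | intermediate
5 | (5-bromopenta-1,3-diyn-1-yl)triisopropylsilane | BrCC#CC#C[Si](C(C)C)(C(C)C)C(C)C | intermediate
6 | 4-hydroxybenzaldehyde | O=Cc1ccc(O)cc1 | starting material
7 | 4-(methoxymethoxy)benzaldehyde | COCOc1ccc(C=O)cc1 | intermediate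
8 | racemic 1-[4-(methoxymethoxy)phenyl]prop-2-yn-1-ol | COCOc1ccc(C(O)C#C)cc1 | intermediate
9 | propiolic acid | C#CC(=O)O | starting material
10 | 3-bromopropiolic acid | OC(=O)C#CBr | intermediate
11 | racemic 6-hydroxy-6-[4-(methoxymethoxy)phenyl]hexa-2,4-diynoic acid | COCOc1ccc(C(O)C#CC#CC(=O)O)cc1 | intermediate
12 | racemic 5-(triisopropylsilyl)penta-2,4-diyn-1-yl 6-hydroxy-6-[4-(methoxymethoxy)phenyl]hexa-2,4-diynoate | COCOc1ccc(C(O)C#CC#CC(=O)OCC#CC#C[Si](C(C)C)(C(C)C)C(C)C)cc1 | intermediate
13 | 5-(triisopropylsilyl)penta-2,4-diyn-1-yl 6-[4-(methoxymethoxy)phenyl]-6-oxohexa-2,4-diynoate | COCOc1ccc(cc1)C(=O)C#CC#CC(=O)OCC#CC#C[Si](C(C)C)(C(C)C)C(C)C | intermediate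
14 | resorcinol | Oc1cccc(O)c1 | starting material
15 | lactone-fused aryne (C2≡C3) with the aroyl group on C1 and the silylethynyl group on C6 | O=C(c1ccc(OCOC)cc1)C1=C(C#C[Si](C(C)C)(C(C)C)C(C)C)C2=C(C(=O)OC2)C#C1 | intermediate
16 | 6-(2,4-dihydroxyphenyl)-5-[4-(methoxymethoxy)benzoyl]-4-[(triisopropylsilyl)ethynyl]-2-benzofuran-1(3H)-one | O=C(c1ccc(OCOC)cc1)c1c(-c2ccc(O)cc2O)cc2C(=O)OCc2c1C#C[Si](C(C)C)(C(C)C)C(C)C | intermediate
17 | 6-[2,4-bis(methoxymethoxy)phenyl]-5-[4-(methoxymethoxy)benzoyl]-4-[(triisopropylsilyl)ethynyl]-2-benzofuran-1(3H)-one | O=C(c1ccc(OCOC)cc1)c1c(-c2ccc(OCOC)cc2OCOC)cc2C(=O)OCc2c1C#C[Si](C(C)C)(C(C)C)C(C)C | intermediate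
18 | potassium 5-[2,4-bis(methoxymethoxy)phenyl]-2-(hydroxymethyl)-4-[4-(methoxymethoxy)benzoyl]-3-[(triisopropylsilyl)ethynyl]benzoate | [K+].[O-]C(=O)c1cc(-c2ccc(OCOC)cc2OCOC)c(C(=O)c2ccc(OCOC)cc2)c(C#C[Si](C(C)C)(C(C)C)C(C)C)c1CO | intermediate
19 | triisopropylsilyl 5-[2,4-bis(methoxymethoxy)phenyl]-4-[4-(methoxymethoxy)benzoyl]-3-[(triisopropylsilyl)ethynyl]-2-{[(triisopropylsilyl)oxy]methyl}benzoate | CC(C)[Si](OC(=O)c1cc(-c2ccc(OCOC)cc2OCOC)c(C(=O)c2ccc(OCOC)cc2)c(C#C[Si](C(C)C)(C(C)C)C(C)C)c1CO[Si](C(C)C)(C(C)C)C(C)C)(C(C)C)C(C)C | intermediate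
20 | 5-[2,4-bis(methoxymethoxy)phenyl]-4-[4-(methoxymethoxy)benzoyl]-3-[(triisopropylsilyl)ethynyl]-2-{[(triisopropylsilyl)oxy]methyl}benzoic acid | OC(=O)c1cc(-c2ccc(OCOC)cc2OCOC)c(C(=O)c2ccc(OCOC)cc2)c(C#C[Si](C(C)C)(C(C)C)C(C)C)c1CO[Si](C(C)C)(C(C)C)C(C)C | intermediate
21 | [2',4'-bis(methoxymethoxy)-4-{[(triisopropylsilyl)oxy]methyl}-3-[(triisopropylsilyl)ethynyl]biphenyl-2-yl][4-(methoxymethoxy)phenyl]methanone | O=C(c1ccc(OCOC)cc1)c1c(-c2ccc(OCOC)cc2OCOC)ccc(CO[Si](C(C)C)(C(C)C)C(C)C)c1C#C[Si](C(C)C)(C(C)C)C(C)C | intermediate
22 | [3-ethynyl-4-(hydroxymethyl)-2',4'-bis(methoxymethoxy)biphenyl-2-yl][4-(methoxymethoxy)phenyl]methanone | O=C(c1ccc(OCOC)cc1)c1c(-c2ccc(OCOC)cc2OCOC)ccc(CO)c1C#C | intermediate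
23 | 4-iodophenol | Oc1ccc(I)cc1 | starting material
24 | 1-iodo-4-(methoxymethoxy)benzene | COCOc1ccc(I)cc1 | intermediate
25 | [4-(hydroxymethyl)-2',4'-bis(methoxymethoxy)-3-{[4-(methoxymethoxy)phenyl]ethynyl}biphenyl-2-yl][4-(methoxymethoxy)phenyl]methanone | O=C(c1ccc(OCOC)cc1)c1c(-c2ccc(OCOC)cc2OCOC)ccc(CO)c1C#Cc1ccc(OCOC)cc1 | intermediate
26 | [4-(methoxymethoxy)phenyl]lithium | [Li]c1ccc(OCOC)cc1 | intermediate
27 | [4-(hydroxymethyl)-2',4'-bis(methoxymethoxy)-3-{[4-(methoxymethoxy)phenyl]ethynyl}biphenyl-2-yl]bis[4-(methoxymethoxy)phenyl]methanol | OC(c1ccc(OCOC)cc1)(c1ccc(OCOC)cc1)c1c(-c2ccc(OCOC)cc2OCOC)ccc(CO)c1C#Cc1ccc(OCOC)cc1 | intermediate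
28 | bis(4-hydroxyphenyl){2',4'-dihydroxy-4-(hydroxymethyl)-3-[(4-hydroxyphenyl)ethynyl]biphenyl-2-yl}methylium chloride | [Cl-].Oc1ccc(cc1)[C+](c1ccc(O)cc1)c1c(-c2ccc(O)cc2O)ccc(CO)c1C#Cc1ccc(O)cc1 | intermediate
29 | selaginellin F | O=C1C=CC(=C(c2ccc(O)cc2)c2c(-c3ccc(O)cc3O)ccc(CO)c2C#Cc2ccc(O)cc2)C=C1 | target

## Step count and least certain steps

Total: 18 steps. Longest linear sequence: 13 steps (for example steps 4, 5, 7, 8, 9, 10, 11, 12, 13, 14, 16, 17, 18 from 6).

Step 10 (key step).
- What may go wrong: the second ring closure may occur at the silyl-bearing terminus, giving the other aryne. Trapping may proceed by O–H addition (aryl ether) or at another resorcinol carbon. Resorcinol may add to the ynone of 13 before cyclisation.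
- Fallback: the carbon nucleophile is replaced by bromide and the biaryl bond is made afterwards. From 13, heating with triethylammonium bromide in 1,2-dichlorobenzene generates aryne 15 and adds HBr across it, bromide at C2 and hydrogen at C3. This gives 6-bromo-5-[4-(methoxymethoxy)benzoyl]-4-[(triisopropylsilyl)ethynyl]-2-benzofuran-1(3H)-one F1. Suzuki–Miyaura coupling of F1 with [2,4-bis(methoxymethoxy)phenyl]boronic acid F2 (Pd(OAc)2, SPhos, K3PO4, toluene/H2O, 80 °C) returns to the route at 17.

Step 13.
- What may go wrong: decarboxylation may be slow, because a silyloxymethyl group activates the ortho position only weakly. At 120 °C the silyl group may migrate to the carboxylate, followed by reclosure to the lactone.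
- Fallback: the carboxyl is removed through nitrogen instead. From 20, DPPA and Et3N in toluene at 80 °C give the acyl azide F3, which rearranges (Curtius) to the isocyanate F4. Aqueous KOH in THF hydrolyses F4 to the aniline F5. Hydrodediazoniation with tert-butyl nitrite in THF at 60 °C returns to the route at 21.

Step 17.
- What may go wrong: addition to a ketone flanked by an aryl and an alkynyl group may be slow. The warming needed to force it may let the lithium alkoxides add to the neighbouring diaryl alkyne.
- Fallback: the carbinol is made before the alkyne is arylated, and is capped. From 21, which has no hydroxyl and an inert silyl alkyne, addition of 26 can be pushed to room temperature. The alkoxide is methylated in the same flask (MeI, DMPU) to give {2',4'-bis(methoxymethoxy)-4-{[(triisopropylsilyl)oxy]methyl}-3-[(triisopropylsilyl)ethynyl]biphenyl-2-yl}bis[4-(methoxymethoxy)phenyl]methyl methyl ether F6. TBAF gives the terminal alkyne alcohol F7, and Sonogashira coupling with 24 gives the methyl ether F8. The acid conditions of step 18 ionise F8 exactly as they ionise 27, so the fallback rejoins the route at 29.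

Step 18.
- What may go wrong: clearing five acetals takes time, and during it the cation is exposed to acid. The ring B ortho-hydroxyl may capture the cationic carbon (closure to a six-membered cyclic ether), the C5 hydroxymethyl may add to the alkyne, or the quinone methide may oligomerise through its phenols.
- Fallback: acid is applied before the carbinol exists and the end is reached with fluoride. From 25, methanolic HCl removes the four acetals to give the tetraphenol ketone F9, which is persilylated (TBSCl, imidazole, DMF) to F10. {4-[(tert-Butyldimethylsilyl)oxy]phenyl}lithium F11, made by halogen–lithium exchange from the commercial silyl ether of 4-bromophenol, adds to F10 to give carbinol F12. TBAF buffered with AcOH at 0 °C frees the hexahydroxy carbinol F13, which loses its tertiary hydroxyl under these near-neutral conditions to rejoin the route at 29.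

## Further compounds

F1 | step 10 | 6-bromo-5-[4-(methoxymethoxy)benzoyl]-4-[(triisopropylsilyl)ethynyl]-2-benzofuran-1(3H)-one | O=C(c1ccc(OCOC)cc1)c1c(Br)cc2C(=O)OCc2c1C#C[Si](C(C)C)(C(C)C)C(C)C
F2 | step 10 | [2,4-bis(methoxymethoxy)phenyl]boronic acid | COCOc1ccc(B(O)O)c(OCOC)c1
F3 | step 13 | 5-[2,4-bis(methoxymethoxy)phenyl]-4-[4-(methoxymethoxy)benzoyl]-3-[(triisopropylsilyl)ethynyl]-2-{[(triisopropylsilyl)oxy]methyl}benzoyl azide | [N-]=[N+]=NC(=O)c1cc(-c2ccc(OCOC)cc2OCOC)c(C(=O)c2ccc(OCOC)cc2)c(C#C[Si](C(C)C)(C(C)C)C(C)C)c1CO[Si](C(C)C)(C(C)C)C(C)C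
F4 | step 13 | [5-isocyanato-2',4'-bis(methoxymethoxy)-4-{[(triisopropylsilyl)oxy]methyl}-3-[(triisopropylsilyl)ethynyl]biphenyl-2-yl][4-(methoxymethoxy)phenyl]methanone | O=C=Nc1cc(-c2ccc(OCOC)cc2OCOC)c(C(=O)c2ccc(OCOC)cc2)c(C#C[Si](C(C)C)(C(C)C)C(C)C)c1CO[Si](C(C)C)(C(C)C)C(C)C
F5 | step 13 | [5-amino-2',4'-bis(methoxymethoxy)-4-{[(triisopropylsilyl)oxy]methyl}-3-[(triisopropylsilyl)ethynyl]biphenyl-2-yl][4-(methoxymethoxy)phenyl]methanone | Nc1cc(-c2ccc(OCOC)cc2OCOC)c(C(=O)c2ccc(OCOC)cc2)c(C#C[Si](C(C)C)(C(C)C)C(C)C)c1CO[Si](C(C)C)(C(C)C)C(C)C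
F6 | step 17 | {2',4'-bis(methoxymethoxy)-4-{[(triisopropylsilyl)oxy]methyl}-3-[(triisopropylsilyl)ethynyl]biphenyl-2-yl}bis[4-(methoxymethoxy)phenyl]methyl methyl ether | COC(c1ccc(OCOC)cc1)(c1ccc(OCOC)cc1)c1c(-c2ccc(OCOC)cc2OCOC)ccc(CO[Si](C(C)C)(C(C)C)C(C)C)c1C#C[Si](C(C)C)(C(C)C)C(C)C
F7 | step 17 | (3-ethynyl-2-{methoxybis[4-(methoxymethoxy)phenyl]methyl}-2',4'-bis(methoxymethoxy)biphenyl-4-yl)methanol | COC(c1ccc(OCOC)cc1)(c1ccc(OCOC)cc1)c1c(-c2ccc(OCOC)cc2OCOC)ccc(CO)c1C#C
F8 | step 17 | (2-{methoxybis[4-(methoxymethoxy)phenyl]methyl}-2',4'-bis(methoxymethoxy)-3-{[4-(methoxymethoxy)phenyl]ethynyl}biphenyl-4-yl)methanol | COC(c1ccc(OCOC)cc1)(c1ccc(OCOC)cc1)c1c(-c2ccc(OCOC)cc2OCOC)ccc(CO)c1C#Cc1ccc(OCOC)cc1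
F9 | step 18 | {2',4'-dihydroxy-4-(hydroxymethyl)-3-[(4-hydroxyphenyl)ethynyl]biphenyl-2-yl}(4-hydroxyphenyl)methanone | O=C(c1ccc(O)cc1)c1c(-c2ccc(O)cc2O)ccc(CO)c1C#Cc1ccc(O)cc1
F10 | step 18 | penta(tert-butyldimethylsilyl) ether of F9 (four aryl silyl ethers and the C5 silyloxymethyl group) | O=C(c1ccc(O[Si](C)(C)C(C)(C)C)cc1)c1c(-c2ccc(O[Si](C)(C)C(C)(C)C)cc2O[Si](C)(C)C(C)(C)C)ccc(CO[Si](C)(C)C(C)(C)C)c1C#Cc1ccc(O[Si](C)(C)C(C)(C)C)cc1
F11 | step 18 | {4-[(tert-butyldimethylsilyl)oxy]phenyl}lithium | [Li]c1ccc(O[Si](C)(C)C(C)(C)C)cc1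
F12 | step 18 | hexa(tert-butyldimethylsilyl)-protected triaryl carbinol (tertiary hydroxyl free) | OC(c1ccc(O[Si](C)(C)C(C)(C)C)cc1)(c1ccc(O[Si](C)(C)C(C)(C)C)cc1)c1c(-c2ccc(O[Si](C)(C)C(C)(C)C)cc2O[Si](C)(C)C(C)(C)C)ccc(CO[Si](C)(C)C(C)(C)C)c1C#Cc1ccc(O[Si](C)(C)C(C)(C)C)cc1
F13 | step 18 | {2',4'-dihydroxy-4-(hydroxymethyl)-3-[(4-hydroxyphenyl)ethynyl]biphenyl-2-yl}bis(4-hydroxyphenyl)methanol | OC(c1ccc(O)cc1)(c1ccc(O)cc1)c1c(-c2ccc(O)cc2O)ccc(CO)c1C#Cc1ccc(O)cc1
A1 | alternative 1 | {2',4'-bis(methoxymethoxy)-4-[(methoxymethoxy)methyl]-3-{[4-(methoxymethoxy)phenyl]ethynyl}biphenyl-2-yl}bis[4-(methoxymethoxy)phenyl]methanol | OC(c1ccc(OCOC)cc1)(c1ccc(OCOC)cc1)c1c(-c2ccc(OCOC)cc2OCOC)ccc(COCOC)c1C#Cc1ccc(OCOC)cc1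
A2 | alternative 1 | 4-fluoro-1-[(methoxymethoxy)methyl]-2-{[4-(methoxymethoxy)phenyl]ethynyl}benzene | COCOCc1ccc(F)cc1C#Cc1ccc(OCOC)cc1
A3 | alternative 1 | [2,4-bis(methoxymethoxy)phenyl]lithium | [Li]c1ccc(OCOC)cc1OCOC
A4 | alternative 1 | bis[4-(methoxymethoxy)phenyl]methanone | O=C(c1ccc(OCOC)cc1)c1ccc(OCOC)cc1
A5 | alternative 2 | 3-(methoxymethoxy)-8-[(methoxymethoxy)methyl]-7-{[4-(methoxymethoxy)phenyl]ethynyl}-6H-benzo[c]chromen-6-one | O=C1Oc2cc(OCOC)ccc2-c2ccc(COCOC)c(C#Cc3ccc(OCOC)cc3)c21
A6 | alternative 2 | 3-(methoxymethoxy)phenyl 6-chloro-3-[(methoxymethoxy)methyl]-2-{[4-(methoxymethoxy)phenyl]ethynyl}benzoate | O=C(Oc1cccc(OCOC)c1)c1c(Cl)ccc(COCOC)c1C#Cc1ccc(OCOC)cc1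
A7 | alternative 3 | propan-2-yl 2',4'-bis(methoxymethoxy)-2-[4-(methoxymethoxy)benzoyl]-3-{[4-(methoxymethoxy)phenyl]ethynyl}biphenyl-4-carboxylate | O=C(c1ccc(OCOC)cc1)c1c(C#Cc2ccc(OCOC)cc2)c(C(=O)OC(C)C)ccc1-c1ccc(OCOC)cc1OCOC
A8 | alternative 3 | [3-iodo-2',4'-bis(methoxymethoxy)biphenyl-2-yl][4-(methoxymethoxy)phenyl]methanone | O=C(c1ccc(OCOC)cc1)c1c(I)cccc1-c1ccc(OCOC)cc1OCOC
A9 | alternative 3 | 1-ethynyl-4-(methoxymethoxy)benzene | C#Cc1ccc(OCOC)cc1
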